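Two questions stood before me: how much target each flask of the row holds at the end, and what shape the row takes.

* amount of target at the end, in percent of the starting material charged for Wednesday's, Friday's, Thursday's, Tuesday's, Sunday's, in this order
* how that number moves from the first to the last of them (rises all the way / falls all the way / rises, then falls / falls, then rises / hardly changes)

| setting | beta | zeta | Wednesday's | Friday's | Thursday's | Tuesday's | Sunday's |
|---|---|---|---|---|---|---|---|
| starting material | 0.011 M | 0.88 M | 0.012 M | 0.030 M | 0.10 M | 0.30 M | 1.0 M |
| reagent | 0.12 M | 0.12 M | 0.120 M | 0.120 M | 0.120 M | 0.120 M | 0.120 M |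
| protic impurity | 0.010 M | 0.010 M | 0.0100 M | 0.0100 M | 0.0100 M | 0.0100 M | 0.0100 M |
| free catalyst | 10 mM | 10 mM | 10 mM | 10 mM | 10 mM | 10 mM | 10 mM |
| remark | run made earlier | run made earlier |  |  |  |  |  |
| time |  |  | 2.5 min | 2.5 min | 2.5 min | 2.5 min | 2.5 min |

- beta (time / s: target / %, starting material / %): 10.0: 0.5, 35.1; 15.0: 1.5, 26.4; 30.0: 4.8, 12.2; 80.0: 14.8, 1.3
- zeta (time / s: target / %, starting material / %): 10.0: 0, 98.4; 15.0: 0, 97.9; 30.0: 0, 97.4; 80.0: 1.9, 96.4

(scatter of a reading: 0.5 percentage points)

- "hardly changes" means that all values lie within two and a half points (for a concentration: within two and a half percent of the largest)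

I looked for the charge at which control changes hands. Zeta, charged far richer than beta, showed 1.9% target at 80.0 s, which is 0.0167 M, and I assumed that this pace held at every rich charge, a pseudo-zero-order behaviour in starting material. A straight line from the start gave a bound from below, 0.0313 M, but zeta still read 0% at 30.0 s, so a line beginning there gave a bound from above, 0.0401 M. Between them lies W, the turnover allowance, the concentration of target the catalyst can turn out in the time.

For a charge c of starting material, a rich flask's yield is therefore W/c, which put Thursday's between 31.3% and 40.1%, Tuesday's between 10.4% and 13.4%, and Sunday's between 3.13% and 4.01%.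

On the lean side I let the protic impurity take its whole charge, which leaves the share 1 − c(impurity)/c. That gave 16.7% for Wednesday's and 66.7% for Friday's, which is less than Friday's W/c. The two branches cross where c equals the impurity charge plus W, between 0.0413 M and 0.0501 M, so I expected the row to rise and then fall.

The forecast gave 25%, 13%, 6.3%, 4.5% and 3.7%, a row that falls all the way, on the ground that "The turnover is therefore catalyst-limited, with a weak assist from free starting material.", which put Thursday's below my lower bound and Sunday's inside my bracket.

The flasks gave 20.8%, 52.0%, 34.0%, 13.1% and 4.09%, a row that rises, then falls.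

    catalyst intermediate B → catalyst intermediate C (k = 0.0550 s⁻¹)
    starting material + protic impurity → quenched substrate (k = 16.0 L mol⁻¹ s⁻¹)
    reagent + free catalyst → catalyst intermediate A (k = 1.30 L mol⁻¹ s⁻¹)
    starting material + catalyst intermediate A → catalyst intermediate B (k = 2.10 L mol⁻¹ s⁻¹)
    catalyst intermediate C ⇌ free catalyst + target (K = 0.180 M, k = 0.160 s⁻¹)

Read through W, Sunday's made 0.0409 M, over my upper bound, and Tuesday's, the second flask, made 0.0393 M, inside it; the row turned at 0.036 M, below my crossing, and Wednesday's stood above its share with 5.78% of the impurity still there. In Wednesday's at 0.108 min, starting material went to the protic impurity 5.5 times as fast as to catalyst intermediate A, and quenched substrate stood at 78.5% of the charge after 2.50 min.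

The numbers in the tables stem from a simulated flask from invented constants; scatter was added.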